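The upper pyran (C ring, O1–C2–C3–C4–C4a–C8a) is opened at C3–C4 and O1–C2. C4 is doubly benzylic, standing between the phloroglucinol A ring and C8′ of the catechin unit, and O1 is ortho to C4a, so O1–C8a–C4a–C4 is a masked o-quinone methide. A chiral enamine of silyloxyacetaldehyde attacks C4 with the future C3, and the regenerated A-ring phenol closes onto the aldehyde carbon (C2). One operation therefore builds the C ring, two bonds and the 3,4-trans pair. The precursor is a diaryl carbinol bearing a 2-hydroxy-4,6-dibenzyloxyphenyl and a penta-O-benzylcatechin-8-yl group. C2 arylation, galloylation at O3 and hydrogenolysis complete the route.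

Key step: step 9

Remarks on the chemistry
- The target is read as (−)-epigallocatechin 3-O-gallate-(4β→8)-(+)-catechin. The upper unit is 2R,3R,4R (2,3-cis, 3,4-trans, hence 2,4-trans) and the lower unit is 2′R,3′S; primed locants denote the lower unit.
- A free ortho-phenol on the aldehyde partner would protonate the aryllithium. It therefore goes through the coupling as a silyl ether and is released in the same operation. The resulting carbinol is acid-labile and is only filtered through triethylamine-deactivated silica before use.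
- The aryl group must enter C2 on the face that also carries the C3 oxygen. A non-participating silyl ether stays on O3 until after the arylation, because an ester there would steer the aryl group to the other face.
- Assumption: (tert-butyldimethylsilyloxy)acetaldehyde and 3,4,5-tris(benzyloxy)benzoic acid are bought. The acid is otherwise made from gallic acid by perbenzylation and saponification.

Step 1
Reactants: 1 (+)-catechin
Product: 2 5,7,3′,4′-tetra-O-benzyl-(+)-catechin (3-OH free)
Conditions: BnBr (4.4 equiv), K2CO3, DMF, 0 °C to rt, Ar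
Reagents that add atoms: benzyl bromide, BrCc1ccccc1
Why: Williamson etherification in which carbonate deprotonates only the four phenols, so the secondary 3-OH stays free and both stereocentres are untouched.

Step 2
Reactants: 2 5,7,3′,4′-tetra-O-benzyl-(+)-catechin
Product: 3 8-bromo-5,7,3′,4′-tetra-O-benzylcatechin
Conditions: NBS (1.0 equiv), CH2Cl2, −78 °C to rt
Reagents that add atoms: N-bromosuccinimide, O=C1CCC(=O)N1Br
Why: Electrophilic aromatic bromination with one equivalent of NBS takes C8 of tetra-O-benzylated catechins in preference to C6, and the catechol-type ring is less activated than the phloroglucinol ring.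

Step 3
Reactants: 3 8-bromo-5,7,3′,4′-tetra-O-benzylcatechin
Product: 4 8-bromo-3,5,7,3′,4′-penta-O-benzylcatechin
Conditions: NaH, BnBr, DMF, 0 °C to rt
Reagents that add atoms: benzyl bromide, BrCc1ccccc1
Why: Williamson etherification of the sodium alkoxide removes the last acidic proton before the lithiation and blocks the lower 3-oxygen, so that later only the upper O3 can be galloylated.

Step 4
Reactants: 5 2,4,6-trihydroxybenzaldehyde
Product: 6 4,6-bis(benzyloxy)-2-hydroxybenzaldehyde
Conditions: BnBr (2.0 equiv), K2CO3 (2.0 equiv), DMF, rt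
Reagents that add atoms: benzyl bromide, BrCc1ccccc1
Why: Williamson etherification under stoichiometric control should stop at the diether, because the remaining hydroxyl is hydrogen-bonded to the formyl oxygen and is the least nucleophilic.

Step 5
Reactants: 6 4,6-bis(benzyloxy)-2-hydroxybenzaldehyde
Product: 7 4,6-bis(benzyloxy)-2-(tert-butyldimethylsilyloxy)benzaldehyde
Conditions: TBSCl, imidazole, DMAP (cat.), DMF, rt
Reagents that add atoms: tert-butyldimethylsilyl chloride, CC(C)(C)[Si](C)(C)Cl
Why: Phenol silylation masks the only acidic proton and restores full electrophilicity to the aldehyde, and the group can later be removed with fluoride without any acid.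

Step 6
Reactants: 8 5-bromo-1,2,3-trimethoxybenzene
Product: 9 5-bromobenzene-1,2,3-triol
Conditions: BBr3 (3.3 equiv), CH2Cl2, −78 °C to rt; then H2O
Reagents that add atoms: none
Why: Lewis-acid cleavage of aryl methyl ethers with BBr3 breaks the O–CH3 bonds by bromide attack on the boron-complexed ethers and leaves the aryl bromide untouched.

Step 7
Reactants: 9 5-bromobenzene-1,2,3-triol
Product: 10 5-bromo-1,2,3-tris(benzyloxy)benzene
Conditions: BnBr (3.3 equiv), K2CO3, DMF, rt to 60 °C, Ar
Reagents that add atoms: benzyl bromide, BrCc1ccccc1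
Why: Threefold Williamson etherification under inert gas (the pyrogallol is air-sensitive in base) gives the B-ring donor with the same protecting group as the rest of the molecule.

Step 8
Reactants: 4 8-bromo-3,5,7,3′,4′-penta-O-benzylcatechin; 7 4,6-bis(benzyloxy)-2-(tert-butyldimethylsilyloxy)benzaldehyde
Product: 13 (2-hydroxy-4,6-dibenzyloxyphenyl)(penta-O-benzylcatechin-8-yl)methanol (both carbinol epimers), via 8-lithio-penta-O-benzylcatechin 11 (not isolated), via silyl-protected carbinol 12 (not isolated)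
Conditions: 4, n-BuLi, THF, −78 °C; 7, −78 to −40 °C; AcOH; then TBAF, 0 °C
Reagents that add atoms: none
Why: Bromine–lithium exchange outruns benzylic deprotonation at −78 °C and the aryllithium adds 1,2 to the masked aldehyde; the new carbinol centre forms unselectively, which is harmless because it becomes planar in step 9, and fluoride frees the phenol whichever oxygen holds the silyl group after a possible O-to-O migration.

Step 9
Reactants: 13 (2-hydroxy-4,6-dibenzyloxyphenyl)(penta-O-benzylcatechin-8-yl)methanol; 14 (tert-butyldimethylsilyloxy)acetaldehyde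
Product: 18 (3R,4R)-5,7-bis(benzyloxy)-3-(tert-butyldimethylsilyloxy)-4-(penta-O-benzylcatechin-8-yl)chroman-2-ol (anomeric mixture), via o-quinone methide 15 (not isolated), via E-enamine 16 (not isolated), via open-chain aldehyde 17 (not isolated)
Conditions: (S)-α,α-diphenylprolinol trimethylsilyl ether (20 mol %), 4-nitrobenzoic acid (20 mol %), 14 (3 equiv), slow addition of 13, CH2Cl2, −20 °C to rt
Reagents that add atoms: none
Why: The weak acid removes water from 13, whose carbinol carbon lies between two trioxygenated rings, to give o-quinone methide 15 (in equilibrium with its diarylmethyl cation), while the amine condenses with 14 to E-enamine 16. Michael-type attack of the nucleophilic enamine carbon on the methide carbon forms C3–C4 and rearomatises the A ring; iminium hydrolysis then releases the catalyst and aldehyde 17, whose phenol adds to the formyl carbon in a 6-exo-trig closure (O1–C2) to give lactol 18. The closest known chemistry is the amine-catalysed formal [4+2] annulation of in situ generated o-quinone methides with enolisable aldehydes to trans-3,4-disubstituted chroman-2-ols, supported by enamine Michael additions of α-oxygenated aldehydes and SN1-type enamine alkylations with electron-rich benzhydrols. C3 (R) is set by the catalyst, whose diphenyl(silyloxy)methyl arm covers one face of the s-trans E-enamine in the same sense as in its nitroalkene Michael additions. C4 (R, trans to C3) follows from an endo-type synclinal transition state in which the methide oxygen lies over the enamine nitrogen and the catechinyl group points outward, away from the silyloxy group, while the anomeric centre is left as a mixture and is erased later. The step needs methide formation on the A ring alone and a configurationally stable C3; the first is secured because only the A ring carries a free phenol, and the second because lactol closure withdraws the α-branched aldehyde from further enamine chemistry.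

Step 10
Reactants: 18 (3R,4R)-3-silyloxy-4-(catechin-8-yl)chroman-2-ol
Product: 19 (3R,4R)-2-acetoxy-5,7-bis(benzyloxy)-3-(tert-butyldimethylsilyloxy)-4-(penta-O-benzylcatechin-8-yl)chroman (anomeric mixture)
Conditions: Ac2O, pyridine, DMAP (cat.), CH2Cl2, 0 °C to rt
Reagents that add atoms: acetic anhydride, CC(=O)OC(C)=O
Why: O-Acylation of the lactol hydroxyl installs an anomeric leaving group, and the anomeric mixture is irrelevant because C2 becomes planar in the next step.

Step 11
Reactants: 19 2-acetoxychroman; 10 5-bromo-1,2,3-tris(benzyloxy)benzene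
Product: 23 (2R,3R,4R)-5,7-bis(benzyloxy)-3-(tert-butyldimethylsilyloxy)-2-[3,4,5-tris(benzyloxy)phenyl]-4-(penta-O-benzylcatechin-8-yl)chroman, via 3,4,5-tris(benzyloxy)phenyllithium 20 (not isolated), via arylzinc bromide 21 (not isolated), via oxocarbenium triflate 22 (not isolated)
Conditions: 10 (3 equiv), n-BuLi, THF, −78 °C; ZnBr2, to 0 °C; solvent switch to toluene; 19 in CH2Cl2, −78 °C; TMSOTf, to −40 °C
Reagents that add atoms: none
Why: Ionisation of the anomeric acetate gives oxocarbenium ion 22, which the arylzinc captures ipso as in a Lewis-acid C-aryl glycosidation; the 3,4-trans pair mimics C2/C3 of a gluco-configured pyranosyl cation, so axial attack on the diequatorial half-chair and the shielding of the other face by the C4 catechinyl group (its 7′-oxygen lies over C2) both send the aryl group anti to the C4 aryl, setting 2R (2,3-cis, 2,4-trans).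

Step 12
Reactants: 23 3-O-silyl 2-arylchroman
Product: 24 (2R,3R,4R)-5,7-bis(benzyloxy)-2-[3,4,5-tris(benzyloxy)phenyl]-4-(penta-O-benzylcatechin-8-yl)chroman-3-ol
Conditions: TBAF (3 equiv), THF, rt to 45 °C
Reagents that add atoms: none
Why: Fluoride-induced Si–O cleavage touches no stereocentre, and because only benzyl ethers are present besides, unbuffered TBAF and gentle warming are tolerated for this hindered ether.

Step 13
Reactants: 24 chroman-3-ol; 25 3,4,5-tris(benzyloxy)benzoic acid
Product: 26 trideca-O-benzyl epigallocatechin 3-O-gallate-(4β→8)-catechin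
Conditions: 25 (3 equiv), DCC, DMAP, CH2Cl2, rt
Reagents that add atoms: none
Why: Steglich esterification acylates the only free hydroxyl at oxygen with retention at C3, and DMAP with excess acid compensates for the axial, hindered position.

Step 14
Reactants: 26 trideca-O-benzyl ester
Product: 27 (−)-epigallocatechin 3-O-gallate-(4β→8)-(+)-catechin (CNP0129434.1)
Conditions: H2 (1 atm), 20 % Pd(OH)2/C, THF/MeOH/H2O, rt; filtration, lyophilisation
Reagents that add atoms: none
Why: Catalytic hydrogenolysis removes all thirteen O-benzyl groups under neutral conditions that leave the gallate ester, the C4–C8′ bond and the five stereocentres intact.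

Compound list
1 | (+)-catechin (2R,3S) | Oc1cc(O)c2c(c1)O[C@H](c1ccc(O)c(O)c1)[C@@H](O)C2 | starting material
2 | 5,7,3′,4′-tetra-O-benzyl-(+)-catechin | c1ccccc1COc1cc(OCc2ccccc2)c2c(c1)O[C@H](c1ccc(OCc3ccccc3)c(OCc3ccccc3)c1)[C@@H](O)C2 | intermediate
3 | 8-bromo-5,7,3′,4′-tetra-O-benzylcatechin | Brc1c(OCc2ccccc2)cc(OCc2ccccc2)c2c1O[C@H](c1ccc(OCc3ccccc3)c(OCc3ccccc3)c1)[C@@H](O)C2 | intermediate
4 | 8-bromo-3,5,7,3′,4′-penta-O-benzylcatechin | Brc1c(OCc2ccccc2)cc(OCc2ccccc2)c2c1O[C@H](c1ccc(OCc3ccccc3)c(OCc3ccccc3)c1)[C@@H](OCc1ccccc1)C2 | intermediate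
5 | 2,4,6-trihydroxybenzaldehyde | O=Cc1c(O)cc(O)cc1O | starting material
6 | 4,6-bis(benzyloxy)-2-hydroxybenzaldehyde | O=Cc1c(O)cc(OCc2ccccc2)cc1OCc1ccccc1 | intermediate
7 | 4,6-bis(benzyloxy)-2-(tert-butyldimethylsilyloxy)benzaldehyde | O=Cc1c(O[Si](C)(C)C(C)(C)C)cc(OCc2ccccc2)cc1OCc1ccccc1 | intermediate
8 | 5-bromo-1,2,3-trimethoxybenzene | COc1cc(Br)cc(OC)c1OC | starting material
9 | 5-bromobenzene-1,2,3-triol | Oc1cc(Br)cc(O)c1O | intermediate
10 | 5-bromo-1,2,3-tris(benzyloxy)benzene | Brc1cc(OCc2ccccc2)c(OCc2ccccc2)c(OCc2ccccc2)c1 | intermediate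
11 | 8-lithio-penta-O-benzylcatechin | [Li]c1c(OCc2ccccc2)cc(OCc2ccccc2)c2c1O[C@H](c1ccc(OCc3ccccc3)c(OCc3ccccc3)c1)[C@@H](OCc1ccccc1)C2 | intermediate
12 | (2-silyloxy-4,6-dibenzyloxyphenyl)(penta-O-benzylcatechin-8-yl)methanol, carbinol epimers | OC(c1c(O[Si](C)(C)C(C)(C)C)cc(OCc2ccccc2)cc1OCc1ccccc1)c1c(OCc2ccccc2)cc(OCc2ccccc2)c2c1O[C@H](c1ccc(OCc3ccccc3)c(OCc3ccccc3)c1)[C@@H](OCc1ccccc1)C2 | intermediate
13 | (2-hydroxy-4,6-dibenzyloxyphenyl)(penta-O-benzylcatechin-8-yl)methanol, carbinol epimers | OC(c1c(O)cc(OCc2ccccc2)cc1OCc1ccccc1)c1c(OCc2ccccc2)cc(OCc2ccccc2)c2c1O[C@H](c1ccc(OCc3ccccc3)c(OCc3ccccc3)c1)[C@@H](OCc1ccccc1)C2 | intermediate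
14 | (tert-butyldimethylsilyloxy)acetaldehyde | O=CCO[Si](C)(C)C(C)(C)C | starting material
15 | A-ring o-quinone methide with the catechin-8-yl group on the methide carbon (exocyclic geometry mobile, not specified) | O=C1C=C(OCc2ccccc2)C=C(OCc2ccccc2)C1=Cc1c(OCc2ccccc2)cc(OCc2ccccc2)c2c1O[C@H](c1ccc(OCc3ccccc3)c(OCc3ccccc3)c1)[C@@H](OCc1ccccc1)C2 | intermediate
16 | E-enamine of 14 with (S)-α,α-diphenylprolinol trimethylsilyl ether | CC(C)(C)[Si](C)(C)O/C=C/N1CCC[C@H]1C(c1ccccc1)(c1ccccc1)O[Si](C)(C)C | intermediate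
17 | (2R,3R)-2-silyloxy-3-(2-hydroxy-4,6-dibenzyloxyphenyl)-3-(penta-O-benzylcatechin-8-yl)propanal | CC(C)(C)[Si](C)(C)O[C@@H](C=O)[C@@H](c2c(OCc3ccccc3)cc(OCc3ccccc3)c3c2O[C@H](c2ccc(OCc4ccccc4)c(OCc4ccccc4)c2)[C@@H](OCc2ccccc2)C3)c1c(OCc2ccccc2)cc(OCc2ccccc2)cc1O | intermediate
18 | (3R,4R)-3-silyloxy-4-(penta-O-benzylcatechin-8-yl)-5,7-dibenzyloxychroman-2-ol, anomers | CC(C)(C)[Si](C)(C)O[C@@H]1[C@@H](c2c(OCc3ccccc3)cc(OCc3ccccc3)c3c2O[C@H](c2ccc(OCc4ccccc4)c(OCc4ccccc4)c2)[C@@H](OCc2ccccc2)C3)c2c(OCc3ccccc3)cc(OCc3ccccc3)cc2OC1O | intermediate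
19 | anomeric acetate of 18 | CC(C)(C)[Si](C)(C)O[C@@H]1[C@@H](c2c(OCc3ccccc3)cc(OCc3ccccc3)c3c2O[C@H](c2ccc(OCc4ccccc4)c(OCc4ccccc4)c2)[C@@H](OCc2ccccc2)C3)c2c(OCc3ccccc3)cc(OCc3ccccc3)cc2OC1OC(C)=O | intermediate
20 | 3,4,5-tris(benzyloxy)phenyllithium | [Li]c1cc(OCc2ccccc2)c(OCc2ccccc2)c(OCc2ccccc2)c1 | intermediate
21 | 3,4,5-tris(benzyloxy)phenylzinc bromide | Br[Zn]c1cc(OCc2ccccc2)c(OCc2ccccc2)c(OCc2ccccc2)c1 | intermediate
22 | (3R,4S)-chroman-2-ylium (O1=C2 oxocarbenium) triflate | CC(C)(C)[Si](C)(C)O[C@@H]1[C@@H](c2c(OCc3ccccc3)cc(OCc3ccccc3)c3c2O[C@H](c2ccc(OCc4ccccc4)c(OCc4ccccc4)c2)[C@@H](OCc2ccccc2)C3)c2c(OCc3ccccc3)cc(OCc3ccccc3)cc2[O+]=C1.[O-]S(=O)(=O)C(F)(F)F | intermediate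
23 | (2R,3R,4R)-3-O-TBS deca-O-benzyl epigallocatechin-(4β→8)-catechin | CC(C)(C)[Si](C)(C)O[C@@H]1[C@@H](c2c(OCc3ccccc3)cc(OCc3ccccc3)c3c2O[C@H](c2ccc(OCc4ccccc4)c(OCc4ccccc4)c2)[C@@H](OCc2ccccc2)C3)c2c(OCc3ccccc3)cc(OCc3ccccc3)cc2O[C@@H]1c1cc(OCc2ccccc2)c(OCc2ccccc2)c(OCc2ccccc2)c1 | intermediate
24 | deca-O-benzyl epigallocatechin-(4β→8)-catechin with free upper 3-OH | O[C@@H]1[C@@H](c2c(OCc3ccccc3)cc(OCc3ccccc3)c3c2O[C@H](c2ccc(OCc4ccccc4)c(OCc4ccccc4)c2)[C@@H](OCc2ccccc2)C3)c2c(OCc3ccccc3)cc(OCc3ccccc3)cc2O[C@@H]1c1cc(OCc2ccccc2)c(OCc2ccccc2)c(OCc2ccccc2)c1 | intermediate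
25 | 3,4,5-tris(benzyloxy)benzoic acid | O=C(O)c1cc(OCc2ccccc2)c(OCc2ccccc2)c(OCc2ccccc2)c1 | starting material
26 | trideca-O-benzyl epigallocatechin 3-O-gallate-(4β→8)-catechin | O=C(O[C@@H]1[C@@H](c2c(OCc3ccccc3)cc(OCc3ccccc3)c3c2O[C@H](c2ccc(OCc4ccccc4)c(OCc4ccccc4)c2)[C@@H](OCc2ccccc2)C3)c2c(OCc3ccccc3)cc(OCc3ccccc3)cc2O[C@@H]1c1cc(OCc2ccccc2)c(OCc2ccccc2)c(OCc2ccccc2)c1)c1cc(OCc2ccccc2)c(OCc2ccccc2)c(OCc2ccccc2)c1 | intermediate
27 | (−)-epigallocatechin 3-O-gallate-(4β→8)-(+)-catechin | O=C(O[C@@H]1[C@@H](c2c(O)cc(O)c3c2O[C@H](c2ccc(O)c(O)c2)[C@@H](O)C3)c2c(O)cc(O)cc2O[C@@H]1c1cc(O)c(O)c(O)c1)c1cc(O)c(O)c(O)c1 | target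

Total step count: 14
Longest linear sequence: 10 steps (1, 2, 3, 8, 9, 10, 11, 12, 13, 14)

Steps most likely to fail

Step 9.
- Facial discrimination at the methide carbon may be insufficient. Both aryl groups on C4 are di-ortho-oxygenated and similar in size, and the 5-benzyloxy group weakens the usual preference of the methide for the geometry that turns the aryl group away from the carbonyl.
- The aldehyde may be consumed by self-aldol reaction, and the catalyst may be tied up by N-addition to the methide.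
- The fallback sets out from 2 and returns at 24, and it replaces the annulation by the cationic flavan coupling.
- 2 is benzylated at O3 (NaH, BnBr, DMF) to penta-O-benzyl-(+)-catechin F1.
- Purchased (−)-epigallocatechin F2 is benzylated on its five phenols (BnBr, K2CO3, DMF) to 5,7,3′,4′,5′-penta-O-benzylepigallocatechin F3.
- DDQ in the presence of 2-ethoxyethanol oxidises C4 of F3 to the 4β-(2-ethoxyethoxy) ether F4.
- TiCl4 in CH2Cl2 at low temperature ionises F4, and an excess of F1 attacks the C4 cation through C8, trans to the 3-hydroxyl, which should give 24 directly.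

Step 11.
- The aryl group may add trans to the neighbouring silyloxy group instead of anti to the C4 aryl group.
- The cation may lose the C3 proton, which amounts to elimination to a 4H-chromene.
- The cation may be captured transannularly by the 7′-oxygen with loss of its benzyl group.
- The fallback sets out from 18 and 10 and returns at 23, and it avoids the cation altogether.
- 10 and magnesium in THF give 3,4,5-tris(benzyloxy)phenylmagnesium bromide F5.
- An excess of F5 adds to the open aldehyde form of 18 under Felkin–Anh control to the anti-configured (1S,2R,3R)-1-aryl-2-silyloxy-3,3-diarylpropan-1-ol F6.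
- Mitsunobu cyclisation of F6 (PPh3, DIAD, toluene, 0 °C) lets the A-ring phenol displace the activated benzylic oxygen with inversion, closing O1–C2 with the 2R configuration of 23.

Step 8.
- Addition between two di-ortho-substituted partners may be slow, with competing protonation of the aryllithium.
- The carbinol may lose water prematurely during work-up.
- The fallback sets out from 4 and returns at 13, and it forms the C4–C4a bond instead of the C4–C8′ bond.
- 4 is lithiated (n-BuLi, THF, −78 °C) and quenched with DMF to 8-formyl-penta-O-benzylcatechin F7.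
- F7, purchased 3,5-bis(benzyloxy)phenol F8 and phenylboronic acid are heated with catalytic propionic acid in toluene under azeotropic removal of water. Boron-templated ortho-hydroxyalkylation of the phenol should then give the 2-phenyl-4H-1,3,2-benzodioxaborin F9.
- H2O2 in THF cleaves the boronate of F9 and releases 13.

Further compounds
F1 | step 9 | penta-O-benzyl-(+)-catechin | c1ccccc1COc1cc(OCc2ccccc2)c2c(c1)O[C@H](c1ccc(OCc3ccccc3)c(OCc3ccccc3)c1)[C@@H](OCc1ccccc1)C2
F2 | step 9 | (−)-epigallocatechin (purchased) | Oc1cc(O)c2c(c1)O[C@H](c1cc(O)c(O)c(O)c1)[C@H](O)C2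
F3 | step 9 | 5,7,3′,4′,5′-penta-O-benzylepigallocatechin | c1ccccc1COc1cc(OCc2ccccc2)c2c(c1)O[C@H](c1cc(OCc3ccccc3)c(OCc3ccccc3)c(OCc3ccccc3)c1)[C@H](O)C2
F4 | step 9 | 4β-(2-ethoxyethoxy)-5,7,3′,4′,5′-penta-O-benzylepigallocatechin | c1ccccc1COc1cc(OCc2ccccc2)c2c(c1)O[C@H](c1cc(OCc3ccccc3)c(OCc3ccccc3)c(OCc3ccccc3)c1)[C@H](O)[C@H]2OCCOCC
F5 | step 11 | 3,4,5-tris(benzyloxy)phenylmagnesium bromide | Br[Mg]c1cc(OCc2ccccc2)c(OCc2ccccc2)c(OCc2ccccc2)c1
F6 | step 11 | (1S,2R,3R)-1-[3,4,5-tris(benzyloxy)phenyl]-2-silyloxy-3-(2-hydroxy-4,6-dibenzyloxyphenyl)-3-(penta-O-benzylcatechin-8-yl)propan-1-ol | CC(C)(C)[Si](C)(C)O[C@@H]([C@@H](O)c1cc(OCc2ccccc2)c(OCc2ccccc2)c(OCc2ccccc2)c1)[C@@H](c2c(OCc3ccccc3)cc(OCc3ccccc3)c3c2O[C@H](c2ccc(OCc4ccccc4)c(OCc4ccccc4)c2)[C@@H](OCc2ccccc2)C3)c1c(OCc2ccccc2)cc(OCc2ccccc2)cc1O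
F7 | step 8 | 8-formyl-penta-O-benzylcatechin | O=Cc1c(OCc2ccccc2)cc(OCc2ccccc2)c2c1O[C@H](c1ccc(OCc3ccccc3)c(OCc3ccccc3)c1)[C@@H](OCc1ccccc1)C2
F8 | step 8 | 3,5-bis(benzyloxy)phenol (purchased) | Oc1cc(OCc2ccccc2)cc(OCc2ccccc2)c1
F9 | step 8 | 5,7-bis(benzyloxy)-2-phenyl-4-(penta-O-benzylcatechin-8-yl)-4H-1,3,2-benzodioxaborin, C4 epimers | c1ccccc1B1OC(c2c(OCc3ccccc3)cc(OCc3ccccc3)c3c2O[C@H](c2ccc(OCc4ccccc4)c(OCc4ccccc4)c2)[C@@H](OCc2ccccc2)C3)c2c(OCc3ccccc3)cc(OCc3ccccc3)cc2O1
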